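**Plan**
- Retrosynthesis: the C6 silyl ether is removed last. Ring B (C5–C10) is opened at C9–C10 to a ring A unit with an exocyclic C10=CH2 alkene whose C5 chain ends in a (Z)-2-alkylidene enal with an acetate at C7. This chain is cut at C7–C8 (aldehyde + alkenyl iodide), the side chain at C12–C13, and the ring A aldehyde at C5–C6.
- Forward: ring A comes from 3-methylcyclohexenone. The ring A aldehyde (steps 1–5) and the side-chain alkenyl iodide (steps 6–9) are joined by a Nozaki–Hiyama–Kishi coupling (step 10). Ring B is closed last (step 13), and one desilylation gives the target.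
- Enabling feature: C9 is the β-carbon of the C7=C8–C17HO enal, and C10 is the methyl-bearing quaternary carbon shared by rings A and B. A tertiary C10 radical (hydrogen-atom transfer to C10=CH2) and a C8-formyl alkene are therefore polarity-matched, and a C7 acetate lets the enolate formed after C–C bond formation regenerate C7=C8.
- Stereochemistry: C6 from Felkin–Anh addition to (R)-glyceraldehyde acetonide, whose own stereocentre is then excised. C5 from the syn-selective Hosomi–Sakurai step. C10 and C9 from ring A and a chair transition state in the key step. Both side-chain alkene geometries from stereospecific alkyne additions and cross-couplings.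

Key step: step 13

Assumption: atom labels follow labdane numbering (ring A = C1–C5 and C10; ring B = C5–C10; C17 = formyl carbon; C11–C16 = side chain). The configuration of the oxygenated C7 in 20–22 and 24 is left unassigned because that centre becomes sp2 in step 13.

Step 1
Reactants: 1 3-methylcyclohex-2-en-1-one
Product: 3 3,3-dimethylcyclohex-1-en-1-yl trifluoromethanesulfonate, via lithium enolate 2 (not isolated)
Conditions: Me2CuLi, Et2O, 0 °C; then PhNTf2, THF, 0 °C to rt
Reagents that add atoms: lithium dimethylcuprate, [Li+].C[Cu-]C; N-phenylbis(trifluoromethanesulfonimide), O=S(=O)(N(c1ccccc1)S(=O)(=O)C(F)(F)F)C(F)(F)F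
Why: Cuprate 1,4-addition creates the gem-dimethyl carbon and delivers the enolate regiospecifically on the side of that carbon, and O-triflation (conjugate addition/enolate trapping) fixes this enol regiochemistry without forming a stereocentre.

Step 2
Reactants: 3 3,3-dimethylcyclohex-1-en-1-yl trifluoromethanesulfonate
Product: 4 [(3,3-dimethylcyclohex-1-en-1-yl)methyl]trimethylsilane
Conditions: Me3SiCH2MgCl, Pd(PPh3)4 (5 mol %), THF, rt
Reagents that add atoms: (trimethylsilyl)methylmagnesium chloride, C[Si](C)(C)C[Mg]Cl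
Why: Kumada cross-coupling of an alkenyl triflate with the silylmethyl Grignard reagent is a standard route to allylsilanes and keeps the alkene next to the gem-dimethyl carbon.

Step 3
Reactants: 4 [(3,3-dimethylcyclohex-1-en-1-yl)methyl]trimethylsilane; 5 (4R)-2,2-dimethyl-1,3-dioxolane-4-carbaldehyde
Product: 6 (S)-[(4R)-2,2-dimethyl-1,3-dioxolan-4-yl][(1R)-2,2-dimethyl-6-methylidenecyclohexyl]methanol
Conditions: BF3·OEt2, CH2Cl2, −78 °C
Reagents that add atoms: none
Why: Hosomi–Sakurai addition through an open antiperiplanar transition state (bond formation at the ring carbon next to the gem-dimethyl group, alkene shift to the exocyclic position) should give the 5,6-syn relationship expected of an allylsilane whose γ-substituent is trans to CH2Si, while Felkin–Anh attack anti to the dioxolane C–O bond under the non-chelating Lewis acid sets C6 as (S) and thereby C5 as (R).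

Step 4
Reactants: 6 (S)-[(4R)-2,2-dimethyl-1,3-dioxolan-4-yl][(1R)-2,2-dimethyl-6-methylidenecyclohexyl]methanol
Product: 7 tert-butyl{(S)-[(4R)-2,2-dimethyl-1,3-dioxolan-4-yl][(1R)-2,2-dimethyl-6-methylidenecyclohexyl]methoxy}dimethylsilane
Conditions: TBSOTf, 2,6-lutidine, CH2Cl2, −78 to 0 °C
Reagents that add atoms: tert-butyldimethylsilyl trifluoromethanesulfonate, CC(C)(C)[Si](C)(C)OS(=O)(=O)C(F)(F)F
Why: Silyl triflate silylation protects the hindered secondary C6 alcohol as an ether that survives every later step up to the final fluoride treatment, with no change at C5 or C6.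

Step 5
Reactants: 7 tert-butyl{(S)-[(4R)-2,2-dimethyl-1,3-dioxolan-4-yl][(1R)-2,2-dimethyl-6-methylidenecyclohexyl]methoxy}dimethylsilane
Product: 9 (2S)-2-[(tert-butyldimethylsilyl)oxy]-2-[(1R)-2,2-dimethyl-6-methylidenecyclohexyl]acetaldehyde, via diol 8 (not isolated)
Conditions: H5IO6, EtOAc, rt
Reagents that add atoms: none
Why: Periodic acid hydrolyses the terminal acetonide and cleaves the resulting glycol in the same flask (oxidative glycol cleavage), which excises the stereocentre borrowed from 5 and leaves the C7 aldehyde without touching C5 or C6.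

Step 6
Reactants: 10 methyl 4-hydroxybut-2-ynoate
Product: 11 methyl (2Z)-4-hydroxy-3-iodobut-2-enoate
Conditions: LiI, AcOH, MeCN, 80 °C
Reagents that add atoms: lithium iodide, [Li+].[I-]
Why: Anti hydroiodination of the ynoate (conjugate addition of iodide, protonation trans to iodine) gives the (Z)-β-iodo enoate, in which iodine is cis to the ester and the hydroxymethyl group is trans, so lactonisation cannot occur.

Step 7
Reactants: 12 3,3-diethoxyprop-1-yne; 13 vinyl bromide
Product: 14 5,5-diethoxypent-1-en-3-yne
Conditions: Pd(PPh3)2Cl2 (2 mol %), CuI (4 mol %), Et3N, THF, rt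
Reagents that add atoms: none
Why: Sonogashira coupling of a terminal alkyne with a vinyl halide is reliable and the acetal is inert to the amine base.

Step 8
Reactants: 14 5,5-diethoxypent-1-en-3-yne; 11 methyl (2Z)-4-hydroxy-3-iodobut-2-enoate
Product: 16 methyl (2E)-8,8-diethoxy-3-(hydroxymethyl)oct-2-en-6-ynoate, via alkylborane 15 (not isolated)
Conditions: 9-BBN, THF, 0 °C to rt; then 11, Pd(dppf)Cl2 (5 mol %), K3PO4, DMF/H2O, rt
Reagents that add atoms: none
Why: 9-BBN should hydroborate the monosubstituted alkene in preference to the internal, acetal-deactivated alkyne with boron at the terminal carbon, and B-alkyl Suzuki–Miyaura coupling with the β-iodo enoate proceeds with retention, so the chain ends up cis to the ester as the target's (E)-alkene requires.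

Step 9
Reactants: 16 methyl (2E)-8,8-diethoxy-3-(hydroxymethyl)oct-2-en-6-ynoate
Product: 18 methyl (2E,6E)-8,8-diethoxy-3-(hydroxymethyl)-7-iodoocta-2,6-dienoate, via alkenylstannane 17 (not isolated)
Conditions: Bu3SnH, Pd(PPh3)2Cl2 (2 mol %), THF, 0 °C; then I2, CH2Cl2, 0 °C
Reagents that add atoms: iodine, II
Why: Palladium-catalysed hydrostannation is a syn addition that places tin on the alkyne carbon next to the electron-withdrawing acetal, and iododestannylation with retention gives the (E)-iodide in which the vinylic hydrogen is cis to iodine; the side-chain hydroxyl is kept free so that no allylic ester is exposed to the palladium hydride.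

Step 10
Reactants: 9 (2S)-2-[(tert-butyldimethylsilyl)oxy]-2-[(1R)-2,2-dimethyl-6-methylidenecyclohexyl]acetaldehyde; 18 methyl (2E,6E)-8,8-diethoxy-3-(hydroxymethyl)-7-iodoocta-2,6-dienoate
Product: 20 methyl (2E,6Z,9S)-9-[(tert-butyldimethylsilyl)oxy]-7-(diethoxymethyl)-9-[(1R)-2,2-dimethyl-6-methylidenecyclohexyl]-8-hydroxy-3-(hydroxymethyl)nona-2,6-dienoate (C8 epimers), via alkenylchromium reagent 19 (not isolated)
Conditions: CrCl2 (4 equiv), NiCl2 (1 mol %), DMSO, rt
Reagents that add atoms: none
Why: Nozaki–Hiyama–Kishi coupling tolerates the ester, the acetal and the free hydroxyl, retains the alkene geometry so that the side chain becomes trans to the new carbinol carbon C7, and adds to the α-silyloxy aldehyde without epimerising C6; the new C7 centre (mainly Felkin) is erased later.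

Step 11
Reactants: 20 methyl (2E,6Z,9S)-9-[(tert-butyldimethylsilyl)oxy]-7-(diethoxymethyl)-9-[(1R)-2,2-dimethyl-6-methylidenecyclohexyl]-8-hydroxy-3-(hydroxymethyl)nona-2,6-dienoate
Product: 21 methyl (2E,6Z,9S)-8-(acetyloxy)-3-[(acetyloxy)methyl]-9-[(tert-butyldimethylsilyl)oxy]-7-(diethoxymethyl)-9-[(1R)-2,2-dimethyl-6-methylidenecyclohexyl]nona-2,6-dienoate
Conditions: Ac2O, pyridine, DMAP (cat.), CH2Cl2, 0 °C to rt
Reagents that add atoms: acetic anhydride, CC(=O)OC(C)=O
Why: One acylation installs both the C16 acetate of the target and the C7 acetate that serves as leaving group in the key step, and it is done before the enal is unmasked so that no amine can add to an activated allylic acetate.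

Step 12
Reactants: 21 methyl (2E,6Z,9S)-8-(acetyloxy)-3-[(acetyloxy)methyl]-9-[(tert-butyldimethylsilyl)oxy]-7-(diethoxymethyl)-9-[(1R)-2,2-dimethyl-6-methylidenecyclohexyl]nona-2,6-dienoate
Product: 22 methyl (2E,6Z,9S)-8-(acetyloxy)-3-[(acetyloxy)methyl]-9-[(tert-butyldimethylsilyl)oxy]-9-[(1R)-2,2-dimethyl-6-methylidenecyclohexyl]-7-formylnona-2,6-dienoate
Conditions: PPTS (cat.), acetone/H2O (10:1), rt
Reagents that add atoms: water, O
Why: Mild acid hydrolysis of the α,β-unsaturated acetal (fast because of the stabilised oxocarbenium ion) should free the enal while the silyl ether, both acetates and the (Z)-geometry (side chain cis to CHO) are retained.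

Step 13
Reactants: 22 methyl (2E,6Z,9S)-8-(acetyloxy)-3-[(acetyloxy)methyl]-9-[(tert-butyldimethylsilyl)oxy]-9-[(1R)-2,2-dimethyl-6-methylidenecyclohexyl]-7-formylnona-2,6-dienoate
Product: 25 methyl (2E)-3-[(acetyloxy)methyl]-5-[(1S,4R,4aR,8aS)-4-[(tert-butyldimethylsilyl)oxy]-2-formyl-5,5,8a-trimethyl-1,4,4a,5,6,7,8,8a-octahydronaphthalen-1-yl]pent-2-enoate, via tertiary radical 23 (not isolated), via acetoxy aldehyde 24 (not isolated)
Conditions: Fe(acac)3 (0.5 equiv), PhSiH3 (2.5 equiv), EtOH/(CH2OH)2 (5:1), 60 °C, degassed; then DBU, CH2Cl2, 0 °C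
Reagents that add atoms: none
Why: Proposed new method: an iron hydride formed from Fe(acac)3 and PhSiH3 should transfer a hydrogen atom to the exocyclic C10=CH2 of ring A to give tertiary radical 23, which adds to C9, the β-carbon of the C8-formyl alkene; the α-formyl radical is then reduced by divalent iron to the enolate, which expels the C7 acetate (E1cB, completed by DBU on any protonated 24) to give the C7=C8 enal. The closest known reaction types are the iron-hydride-initiated Giese cyclisation with radical–polar crossover onto enals and enones and the radical addition–elimination of Morita–Baylis–Hillman acetates, which have not been combined in a closure onto a β-substituted 2-(1-acetoxyalkyl)enal. Ring B (C5–C10) closes in the 6-endo-trig mode because exo attack at the fully substituted, electron-poor α-carbon C8 is disfavoured by both sterics and polarity. C10 is controlled by ring A: C9 enters equatorially, away from the axial C4 methyl, which gives the trans ring fusion. C9 is controlled by a chair transition state in which the C6 silyloxy group is equatorial and the side chain, being trans to the C7 tether across the (Z)-enal, becomes equatorial and cis to the C10 methyl. The step needs hydrogen-atom transfer to the 1,1-disubstituted alkene in preference to the enal and the trisubstituted enoate, which the electron-rich, unhindered character of that alkene should secure, and it needs the (Z)-geometry of 22 to survive, which the neutral medium allows.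

Step 14
Reactants: 25 methyl (2E)-3-[(acetyloxy)methyl]-5-[(1S,4R,4aR,8aS)-4-[(tert-butyldimethylsilyl)oxy]-2-formyl-5,5,8a-trimethyl-1,4,4a,5,6,7,8,8a-octahydronaphthalen-1-yl]pent-2-enoate
Product: 26 methyl (2E)-3-[(acetyloxy)methyl]-5-[(1S,4R,4aR,8aS)-2-formyl-4-hydroxy-5,5,8a-trimethyl-1,4,4a,5,6,7,8,8a-octahydronaphthalen-1-yl]pent-2-enoate
Conditions: HF·pyridine, pyridine, THF, 0 °C to rt
Reagents that add atoms: none
Why: Buffered fluoride desilylation removes the last helper group and should leave the enal, the acetate, the methyl ester and the configuration of the allylic C6 alcohol untouched.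

**Compound list**
1 | 3-methylcyclohex-2-en-1-one | CC1=CC(=O)CCC1 | starting material
2 | lithium 3,3-dimethylcyclohex-1-en-1-olate | [Li+].[O-]C1=CC(C)(C)CCC1 | intermediate
3 | 3,3-dimethylcyclohex-1-en-1-yl trifluoromethanesulfonate | CC1(C)CCCC(OS(=O)(=O)C(F)(F)F)=C1 | intermediate
4 | [(3,3-dimethylcyclohex-1-en-1-yl)methyl]trimethylsilane | C[Si](C)(C)CC1=CC(C)(C)CCC1 | intermediate
5 | (4R)-2,2-dimethyl-1,3-dioxolane-4-carbaldehyde ((R)-glyceraldehyde acetonide) | O=C[C@H]1COC(C)(C)O1 | starting material
6 | (S)-[(4R)-2,2-dimethyl-1,3-dioxolan-4-yl][(1R)-2,2-dimethyl-6-methylidenecyclohexyl]methanol | CC1(C)OC[C@@H](O1)[C@@H](O)[C@@H]1C(C)(C)CCCC1=C | intermediate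
7 | tert-butyl{(S)-[(4R)-2,2-dimethyl-1,3-dioxolan-4-yl][(1R)-2,2-dimethyl-6-methylidenecyclohexyl]methoxy}dimethylsilane | CC1(C)OC[C@@H](O1)[C@@H](O[Si](C)(C)C(C)(C)C)[C@@H]1C(C)(C)CCCC1=C | intermediate
8 | (2R,3S)-3-[(tert-butyldimethylsilyl)oxy]-3-[(1R)-2,2-dimethyl-6-methylidenecyclohexyl]propane-1,2-diol | OC[C@@H](O)[C@@H](O[Si](C)(C)C(C)(C)C)[C@@H]1C(C)(C)CCCC1=C | intermediate
9 | (2S)-2-[(tert-butyldimethylsilyl)oxy]-2-[(1R)-2,2-dimethyl-6-methylidenecyclohexyl]acetaldehyde | O=C[C@@H](O[Si](C)(C)C(C)(C)C)[C@@H]1C(C)(C)CCCC1=C | intermediate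
10 | methyl 4-hydroxybut-2-ynoate | COC(=O)C#CCO | starting material
11 | methyl (2Z)-4-hydroxy-3-iodobut-2-enoate | COC(=O)/C=C(\I)CO | intermediate
12 | 3,3-diethoxyprop-1-yne | CCOC(OCC)C#C | starting material
13 | vinyl bromide | C=CBr | starting material
14 | 5,5-diethoxypent-1-en-3-yne | CCOC(OCC)C#CC=C | intermediate
15 | 9-(5,5-diethoxypent-3-yn-1-yl)-9-borabicyclo[3.3.1]nonane | CCOC(OCC)C#CCCB1C2CCCC1CCC2 | intermediate
16 | methyl (2E)-8,8-diethoxy-3-(hydroxymethyl)oct-2-en-6-ynoate | COC(=O)/C=C(\CCC#CC(OCC)OCC)CO | intermediate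
17 | methyl (2E,6E)-8,8-diethoxy-3-(hydroxymethyl)-7-(tributylstannyl)octa-2,6-dienoate | COC(=O)/C=C(\CC/C=C(/[Sn](CCCC)(CCCC)CCCC)C(OCC)OCC)CO | intermediate
18 | methyl (2E,6E)-8,8-diethoxy-3-(hydroxymethyl)-7-iodoocta-2,6-dienoate | COC(=O)/C=C(\CC/C=C(/I)C(OCC)OCC)CO | intermediate
19 | alkenylchromium dichloride formed from 18 (chromium in place of iodine, geometry retained) | COC(=O)/C=C(\CC/C=C(/[Cr](Cl)Cl)C(OCC)OCC)CO | intermediate
20 | methyl (2E,6Z,9S)-9-[(tert-butyldimethylsilyl)oxy]-7-(diethoxymethyl)-9-[(1R)-2,2-dimethyl-6-methylidenecyclohexyl]-8-hydroxy-3-(hydroxymethyl)nona-2,6-dienoate (C8 epimers) | COC(=O)/C=C(\CC/C=C(/C(O)[C@@H](O[Si](C)(C)C(C)(C)C)[C@@H]1C(C)(C)CCCC1=C)C(OCC)OCC)CO | intermediate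
21 | methyl (2E,6Z,9S)-8-(acetyloxy)-3-[(acetyloxy)methyl]-9-[(tert-butyldimethylsilyl)oxy]-7-(diethoxymethyl)-9-[(1R)-2,2-dimethyl-6-methylidenecyclohexyl]nona-2,6-dienoate (C8 epimers) | COC(=O)/C=C(\CC/C=C(/C(OC(C)=O)[C@@H](O[Si](C)(C)C(C)(C)C)[C@@H]1C(C)(C)CCCC1=C)C(OCC)OCC)COC(C)=O | intermediate
22 | methyl (2E,6Z,9S)-8-(acetyloxy)-3-[(acetyloxy)methyl]-9-[(tert-butyldimethylsilyl)oxy]-9-[(1R)-2,2-dimethyl-6-methylidenecyclohexyl]-7-formylnona-2,6-dienoate (C8 epimers) | COC(=O)/C=C(\CC/C=C(/C(OC(C)=O)[C@@H](O[Si](C)(C)C(C)(C)C)[C@@H]1C(C)(C)CCCC1=C)C=O)COC(C)=O | intermediate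
23 | tertiary C10 radical of 22 (hydrogen added to the exocyclic CH2, radical on the ring carbon that now bears a methyl group) | COC(=O)/C=C(\CC/C=C(/C(OC(C)=O)[C@@H](O[Si](C)(C)C(C)(C)C)[C@@H]1C(C)(C)CCC[C]1C)C=O)COC(C)=O | intermediate
24 | ring-closed β-acetoxy aldehyde: the C7-acetoxy, C8-formyl (C8–H) decalin, ring-fusion, C6 and C9 centres as in 25, C7 and C8 unassigned | COC(=O)/C=C(\CC[C@@H]1C(C=O)C(OC(C)=O)[C@@H](O[Si](C)(C)C(C)(C)C)[C@@H]2C(C)(C)CCC[C@@]12C)COC(C)=O | intermediate
25 | methyl (2E)-3-[(acetyloxy)methyl]-5-[(1S,4R,4aR,8aS)-4-[(tert-butyldimethylsilyl)oxy]-2-formyl-5,5,8a-trimethyl-1,4,4a,5,6,7,8,8a-octahydronaphthalen-1-yl]pent-2-enoate | COC(=O)/C=C(\CC[C@@H]1C(C=O)=C[C@@H](O[Si](C)(C)C(C)(C)C)[C@@H]2C(C)(C)CCC[C@@]12C)COC(C)=O | intermediate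
26 | methyl (2E)-3-[(acetyloxy)methyl]-5-[(1S,4R,4aR,8aS)-2-formyl-4-hydroxy-5,5,8a-trimethyl-1,4,4a,5,6,7,8,8a-octahydronaphthalen-1-yl]pent-2-enoate | COC(=O)/C=C(\CC[C@@H]1C(C=O)=C[C@@H](O)[C@@H]2C(C)(C)CCC[C@@]12C)COC(C)=O | target

**Step count**
Total: 14 steps. Longest linear sequence: 10 steps (steps 1–5, then 10–14).

**Steps most likely to fail**

Step 13 (proposed new method). The tertiary radical may be reduced to the hydrocarbon before it cyclises. Reversible hydrogen-atom transfer may move the alkene into ring A and erode C5. The iron hydride may also attack the enal instead of the ring A alkene. Fallback, by known chemistry, setting out from 22: Markovnikov hydrochlorination of the exocyclic alkene (anhydrous HCl, CH2Cl2, −78 °C) should give the tertiary chloride F1. A classical tin hydride chain reaction (Bu3SnH, AIBN, benzene, 80 °C, slow addition) then generates the same C10 radical without a metal hydride, closes ring B 6-endo and ends by hydrogen transfer from tin to give β-acetoxy aldehyde 24. DBU eliminates acetic acid and the route is rejoined at 25.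

Step 3. The allylsilane may react sluggishly at the ring carbon flanked by the gem-dimethyl group, and facial selectivity toward the glyceraldehyde (Felkin–Anh against chelation) or survival of the acetonide under the Lewis acid may be poor. Fallback, setting out from 4: a catalyst-controlled addition to ethyl glyoxylate with a BINOL/Ti(OiPr)4 catalyst (the BINOL enantiomer that delivers the (S)-carbinol, expected to be (S)-BINOL by analogy with glyoxylate-ene reactions) should give the hydroxy ester F2. Silylation (TBSOTf, 2,6-lutidine) gives the silyl ether F3, and i-Bu2AlH at −78 °C reduces the ester to the aldehyde, rejoining the route at 9. Facial control then rests on the catalyst and not on the aldehyde, and no acetonide is exposed to BF3.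

Step 8. Hydroboration of the conjugated enyne may compete at the alkyne or give mixtures, and the free hydroxyl of 11 may slow transmetalation. Fallback, setting out from 12: deprotonation (n-BuLi) and opening of ethylene oxide (BF3·OEt2, THF, −78 °C) gives the homopropargylic alcohol F4. Iodination (I2, PPh3, imidazole) gives the iodide F5, and zinc insertion (Zn, LiCl, THF) gives the alkylzinc iodide F6. Negishi coupling of F6 (in excess) with 11 (Pd(PPh3)4, THF, rt) forms the same C12–C13 bond with retention and returns to 16.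

**Further compounds**
F1 | step 13 | tertiary chloride: HCl adduct of 22 at the exocyclic alkene (2-chloro-2,6,6-trimethylcyclohexyl ring; other centres and both alkene geometries as in 22; chlorine-bearing carbon unassigned) | COC(=O)/C=C(\CC/C=C(/C(OC(C)=O)[C@@H](O[Si](C)(C)C(C)(C)C)[C@@H]1C(C)(C)CCCC1(C)Cl)C=O)COC(C)=O
F2 | step 3 | ethyl (2S)-2-[(1R)-2,2-dimethyl-6-methylidenecyclohexyl]-2-hydroxyacetate | CCOC(=O)[C@@H](O)[C@@H]1C(C)(C)CCCC1=C
F3 | step 3 | ethyl (2S)-2-[(tert-butyldimethylsilyl)oxy]-2-[(1R)-2,2-dimethyl-6-methylidenecyclohexyl]acetate | CCOC(=O)[C@@H](O[Si](C)(C)C(C)(C)C)[C@@H]1C(C)(C)CCCC1=C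
F4 | step 8 | 5,5-diethoxypent-3-yn-1-ol | CCOC(OCC)C#CCCO
F5 | step 8 | 5,5-diethoxy-1-iodopent-3-yne | CCOC(OCC)C#CCCI
F6 | step 8 | (5,5-diethoxypent-3-yn-1-yl)zinc iodide | CCOC(OCC)C#CCC[Zn]I
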